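## The problem

Cardopatine 12 is a C2-symmetric trans-1,2-disubstituted cyclobutane. Ring carbons C1 and C2 are (R)-configured methines, each bearing one hydrogen and the sp carbon of a (2,2'-bithiophen-5-yl)ethynyl arm; C3 and C4 are plain methylenes. The four-membered ring can be bought, so the real task is the absolute configuration of two adjacent, identical stereocentres that carry no heteroatom and no carbonyl group. Once the alkynes are in place, nothing is left for a catalyst to grip or for a base to correct. The two stereocentres are each other's only stereochemical neighbour, so one can control the other: a trigonal C1 has its two faces told apart by the C2 substituent alone, and that bias points to trans. The strategic bonds are the two C(sp3)–C(sp) bonds between ring and arms. Polar chemistry serves them badly: a secondary cyclobutyl electrophile resists substitution, and in a symmetric 1,2-dicarbonyl precursor epimerisation at either centre passes through the meso cis form and racemises the trans one. The arylalkyne–bithiophene arms are electron-rich, light-sensitive and open to electrophiles and oxidants at C5', and the strained ring with two propargylic positions should not meet cationic or hot conditions.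

The feature the plan uses is that each ring methine carries exactly one exocyclic carbon, which is an sp carbon in 12 and a carboxyl carbon in the cyclobutane-1,2-dicarboxylic series. A carboxyl group can be exchanged for an alkynyl group through a planar cyclobutyl radical whose capture is steered by the neighbouring methine. The cis-diacid anhydride 5 has a mirror plane through the midpoints of the C1–C2 and C3–C4 bonds, so a single desymmetrising event fixes the absolute configuration.

## Retrosynthesis

**12 to 11 and 8.** The ring C(sp3)–C(sp) bond of one arm is cut, giving the redox-active ester 11 and the alkynylmagnesium 8. The neighbouring cut, C(sp)–C5(thienyl), would leave the stereochemical problem untouched and would need a terminal alkyne on the ring. Cutting both ring–arm bonds in one flask would forbid purification between the two radical events, so a facial lapse in the first would surface as the enantiomer of 12. Precursor 11 holds one arm and one stereocentre that matters. The forward reaction must capture the radical anti to the arm already present; a lapse gives the meso cis isomer, never the enantiomer.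

**11 to 10 to 9.** Only C–O bonds are changed: 11 is the N-hydroxytetrachlorophthalimide ester of acid 10, and 10 comes from methyl ester 9. The ester of 9 is the latent form of the second radical precursor. The forward steps must not touch the propargylic stereocentre; the configuration at the carboxyl-bearing carbon is irrelevant because it is erased in the next radical step.

**9 to 7 and 8 (key disconnection).** The other ring C(sp3)–C(sp) bond is cut, giving the redox-active ester 7 of hemiester 6 and again 8. This cut brings the whole arm in one piece, where a Sonogashira cut would bring two carbons at a time. It also makes the carboxyl group of a desymmetrised meso anhydride the direct placeholder for the alkyne. Precursor 7 is a C7 ring fragment two steps from 5, whereas 9 already holds the trans relationship and the full arm. The forward reaction must deliver the alkynyl group anti to the vicinal CO2Me group, which corrects the cis configuration of 7 to trans in the same event.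

**7 to 6 to 5.** One acyl C–O bond is cut: 6 is the methanolysis product of meso anhydride 5, and 7 is its activated ester. This is the only step that brings in absolute configuration, and it does so by telling two enantiotopic carbonyl groups apart. The cis relationship in 6 is no defect, since the acid-bearing carbon is destined to become a radical. Anhydride 5 is achiral and commercial.

**8 to 4 to 3 to 1 and 2.** The C5(thienyl)–C(sp) bond is cut. Reagent 8 is the magnesium acetylide of 4, made once as a titrated stock solution that serves both alkynylations. Alkyne 4 is the desilylated form of 3, and 3 is the Sonogashira product of commercial bromide 1 and silylalkyne 2. Monofunctional 1 avoids any selectivity problem on 2,2'-bithiophene itself.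

## Roads not taken

Alternative 1: The most obvious cut is at both C(sp)–C5(thienyl) bonds. (1R,2R)-1,2-Diethynylcyclobutane A3 would be coupled twice with bromide 1 by Sonogashira reaction. A3 would come from (1R,2R)-cyclobutane-1,2-dicarbaldehyde A2 by two-fold Ohira–Bestmann homologation, and A2 from resolved (1R,2R)-cyclobutane-1,2-dicarboxylic acid A1 by reduction and oxidation. The chosen plan is better on three counts:
- The configuration of A1 comes from a resolution that discards half the material.
- In A2 both stereocentres are α to a formyl group, and the basic homologation conditions are those that epimerise such centres. Because A2 is C2-symmetric, epimerisation at either carbon leads through the meso cis form to the enantiomer, so erosion appears as loss of enantiopurity. In the chosen route only one centre is ever labile and its neighbour is fixed.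
- A3 is a volatile C8 diyne that has to be handled in solution.

Alternative 2: Cut ring bonds C1–C2 and C3–C4 at once, by head-to-head [2+2] photodimerisation of the enyne 5-(but-3-en-1-yn-1-yl)-2,2'-bithiophene A4 under triplet sensitisation. This is the shortest route on paper. However, the monomer offers no binding site through which a chiral sensitiser or template could set absolute configuration. Ring closure of the intermediate 1,4-diradical does not discriminate between cis and trans. The product also keeps the absorbing chromophore, which invites cycloreversion. Compound 12 would be formed as a racemate in a mixture, so the stereochemical problem would be moved to a separation.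

Alternative 3: Cut only the C1–C2 bond, by ring contraction of (2S,5S)-2,5-bis[(trimethylsilyl)ethynyl]pyrrolidine A5. N-Amination with an iodonitrene and loss of N2 would join C2 to C5 with retention. A5 would come from (3R,6R)-1,8-bis(trimethylsilyl)octa-1,7-diyne-3,6-diol A6 by sulfonylation of both hydroxyl groups and double displacement with ammonia. A6 would come from two-directional asymmetric transfer hydrogenation of the bis-ynone A7. The asymmetric step is attractive, but the plan has three weaknesses:
- The contraction passes through a diradical state stabilised by two alkynes, which favours fragmentation into two enyne halves and loss of stereochemical memory.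
- The hypervalent iodine oxidant is not compatible with bithiophene, so silyl alkynes, a desilylation and a double Sonogashira coupling must follow.
- Propargylic sulfonates invite SN2' displacement.

The chosen plan reaches 12 in fewer steps and keeps every stereochemical lapse separable as a diastereomer.

Key step: step 6

Assumption: quinine is taken to deliver methanol to the same enantiotopic carbonyl group of 5 as in other monocyclic meso anhydrides, giving (1S,2R)-6; if the sense were opposite, quinidine would replace quinine in step 3 and nothing else would change.

## Steps

Compounds 4, 8 and 9 to 12 are handled with exclusion of light.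

Step 1
Reactants: 1 5-bromo-2,2'-bithiophene; 2 ethynyltrimethylsilane
Product: 3 5-[(trimethylsilyl)ethynyl]-2,2'-bithiophene
Conditions: PdCl2(PPh3)2 (2 mol%), CuI (4 mol%), Et3N, THF, 50 °C
Reagents that add atoms: none
Why: Sonogashira coupling; zerovalent palladium inserts into the only C–Br bond of the electron-rich bromothiophene, and the silyl group keeps the alkyne monofunctional.

Step 2
Reactants: 3 5-[(trimethylsilyl)ethynyl]-2,2'-bithiophene
Product: 4 5-ethynyl-2,2'-bithiophene
Conditions: K2CO3 (0.2 equiv), MeOH/THF, rt
Reagents that add atoms: none
Why: Methoxide-catalysed protodesilylation of a C(sp)–Si bond; nothing else in 3 reacts, and 4 should be kept cold and dark and used promptly.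

Step 3
Reactants: 5 cis-cyclobutane-1,2-dicarboxylic anhydride
Product: 6 (1S,2R)-2-(methoxycarbonyl)cyclobutane-1-carboxylic acid
Conditions: quinine (1.1 equiv), MeOH (3 equiv), toluene, −55 °C; then aq. HCl
Reagents that add atoms: methanol, CO
Why: Cinchona-alkaloid-mediated desymmetrising methanolysis of a meso anhydride; the quinine–methanol complex attacks one of the two enantiotopic carbonyl groups, so no stereocentre is formed but the two are told apart. The ester-bearing carbon (R) is the centre that is kept until step 9.

Step 4
Reactants: 6 (1S,2R)-2-(methoxycarbonyl)cyclobutane-1-carboxylic acid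
Product: 7 1-(4,5,6,7-tetrachloro-1,3-dioxoisoindolin-2-yl) 2-methyl (1S,2R)-cyclobutane-1,2-dicarboxylate
Conditions: N-hydroxytetrachlorophthalimide (1.0 equiv), DIC (1.1 equiv), DMAP (0.1 equiv), CH2Cl2, rt
Reagents that add atoms: N-hydroxytetrachlorophthalimide, O=C1N(O)C(=O)c2c(Cl)c(Cl)c(Cl)c(Cl)c12
Why: Carbodiimide esterification to the redox-active ester; no base strong enough to touch the α-carbon of the methyl ester is present, and the configuration of the activated carbon no longer matters.

Step 5
Reactants: 4 5-ethynyl-2,2'-bithiophene
Product: 8 [(2,2'-bithiophen-5-yl)ethynyl]magnesium bromide (stock solution in THF, about 0.3 M)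
Conditions: EtMgBr (0.95 equiv), THF, 0 °C to 40 °C, 1 h; titrated, kept under argon at 0–5 °C in the dark
Reagents that add atoms: ethylmagnesium bromide, CC[Mg]Br
Why: Acid–base metalation of a terminal alkyne by an alkyl Grignard reagent, made irreversible by loss of ethane; the slight deficit of EtMgBr leaves no ethyl nucleophile behind and the thiophene C–H bonds are not acidic enough to react. The batch is sized for both alkynylations: one portion goes into step 6 at once, the remainder is stored and re-titrated before step 9.

Step 6
Reactants: 7 1-(4,5,6,7-tetrachloro-1,3-dioxoisoindolin-2-yl) 2-methyl (1S,2R)-cyclobutane-1,2-dicarboxylate; 8 [(2,2'-bithiophen-5-yl)ethynyl]magnesium bromide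
Product: 9 methyl (1R,2R)-2-[(2,2'-bithiophen-5-yl)ethynyl]cyclobutane-1-carboxylate
Conditions: 8 (1.7 equiv, THF solution from step 5), slow addition to 7, FeBr2·H2O (20 mol%), NMP/THF, −15 °C; aq. HCl
Reagents that add atoms: none
Why: Iron-catalysed decarboxylative alkynylation of a redox-active ester; the closest known reaction type is the iron- or nickel-catalysed decarboxylative cross-coupling of secondary N-hydroxytetrachlorophthalimide esters with alkynyl Grignard or alkynylzinc reagents, as used in sequence on desymmetrised cyclic hemiesters. The alkynylmagnesium 8 reduces FeBr2 to a low-valent alkynyl iron species, which transfers one electron to the tetrachlorophthalimide ester of 7; the radical anion fragments to tetrachlorophthalimide anion, CO2 and a secondary cyclobutyl radical at the ring carbon that carried the activated carboxyl group, and this radical recombines with the alkynyl iron species, which forms the C(sp3)–C(sp) bond by reductive elimination. No ring is closed. The one new stereocentre (C2 of 9) arises from a planar, configurationally free radical, so the cis configuration it had in 7 is erased; it is set by the adjacent stereocentre C1, whose CO2Me group blocks one face of the nearly flat four-membered ring, so the bulky metal-bound alkynyl group is delivered anti and the trans (1R,2R) product results. The step is therefore stereoconvergent: either epimer at the carboxyl-bearing carbon would give the same radical and the same product. Three selectivities are needed: facial selectivity (secured by the vicinal ester, which a cis approach would have to eclipse), chemoselectivity of 8 for electron transfer over addition to the activated ester or the methyl ester (secured by the fast catalytic cycle at −15 °C and slow addition of 8), and integrity of the ester α-carbon C1 (secured by the low basicity of an alkynylmagnesium at this temperature). The minor cis diastereomer, which would carry the wrong configuration forward, is removed by chromatography at this stage.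

Step 7
Reactants: 9 methyl (1R,2R)-2-[(2,2'-bithiophen-5-yl)ethynyl]cyclobutane-1-carboxylate
Product: 10 (1R,2R)-2-[(2,2'-bithiophen-5-yl)ethynyl]cyclobutane-1-carboxylic acid
Conditions: LiOH·H2O (2 equiv), THF/H2O 3:1, 0 °C to rt; then 1 M HCl to pH 3
Reagents that add atoms: lithium hydroxide, [Li+].[OH-]
Why: Saponification of a methyl ester; the propargylic C2–H is not acidic under these conditions, and any epimerisation at C1 is without consequence because C1 becomes a radical in step 9.

Step 8
Reactants: 10 (1R,2R)-2-[(2,2'-bithiophen-5-yl)ethynyl]cyclobutane-1-carboxylic acid
Product: 11 4,5,6,7-tetrachloro-1,3-dioxoisoindolin-2-yl (1R,2R)-2-[(2,2'-bithiophen-5-yl)ethynyl]cyclobutane-1-carboxylate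
Conditions: N-hydroxytetrachlorophthalimide (1.0 equiv), DIC (1.1 equiv), DMAP (0.1 equiv), CH2Cl2, rt
Reagents that add atoms: N-hydroxytetrachlorophthalimide, O=C1N(O)C(=O)c2c(Cl)c(Cl)c(Cl)c(Cl)c12
Why: The same carbodiimide esterification as in step 4; the neutral conditions spare the alkyne and the bithiophene.

Step 9
Reactants: 11 4,5,6,7-tetrachloro-1,3-dioxoisoindolin-2-yl (1R,2R)-2-[(2,2'-bithiophen-5-yl)ethynyl]cyclobutane-1-carboxylate; 8 [(2,2'-bithiophen-5-yl)ethynyl]magnesium bromide
Product: 12 cardopatine
Conditions: 8 (1.7 equiv, stored THF solution from step 5, re-titrated), slow addition to 11, FeBr2·H2O (20 mol%), NMP/THF, −15 °C, dark; aq. HCl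
Reagents that add atoms: none
Why: Second iron-catalysed decarboxylative alkynylation of a secondary redox-active ester; the cyclobutyl radical at C1 is captured anti to the rigid arm at C2, which relays the configuration fixed in step 3 to the last stereocentre. A lapse in facial control gives the meso cis isomer and not the enantiomer, and it is removed by chromatography.

## Compound list

1 | 5-bromo-2,2'-bithiophene | Brc1ccc(-c2cccs2)s1 | starting material
2 | ethynyltrimethylsilane | C#C[Si](C)(C)C | starting material
3 | 5-[(trimethylsilyl)ethynyl]-2,2'-bithiophene | C[Si](C)(C)C#Cc1ccc(-c2cccs2)s1 | intermediate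
4 | 5-ethynyl-2,2'-bithiophene | C#Cc1ccc(-c2cccs2)s1 | intermediate
5 | cis-cyclobutane-1,2-dicarboxylic anhydride (meso; 3-oxabicyclo[3.2.0]heptane-2,4-dione) | O=C3OC(=O)[C@H]1CC[C@H]13 | starting material
6 | (1S,2R)-2-(methoxycarbonyl)cyclobutane-1-carboxylic acid | OC(=O)[C@H]1CC[C@H]1C(=O)OC | intermediate
7 | 1-(4,5,6,7-tetrachloro-1,3-dioxoisoindolin-2-yl) 2-methyl (1S,2R)-cyclobutane-1,2-dicarboxylate | O=C(ON3C(=O)c4c(Cl)c(Cl)c(Cl)c(Cl)c4C3=O)[C@H]1CC[C@H]1C(=O)OC | intermediate
8 | [(2,2'-bithiophen-5-yl)ethynyl]magnesium bromide | Br[Mg]C#Cc1ccc(-c2cccs2)s1 | intermediate
9 | methyl (1R,2R)-2-[(2,2'-bithiophen-5-yl)ethynyl]cyclobutane-1-carboxylate | C(#C[C@@H]1CC[C@H]1C(=O)OC)c1ccc(-c2cccs2)s1 | intermediate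
10 | (1R,2R)-2-[(2,2'-bithiophen-5-yl)ethynyl]cyclobutane-1-carboxylic acid | C(#C[C@@H]1CC[C@H]1C(=O)O)c1ccc(-c2cccs2)s1 | intermediate
11 | 4,5,6,7-tetrachloro-1,3-dioxoisoindolin-2-yl (1R,2R)-2-[(2,2'-bithiophen-5-yl)ethynyl]cyclobutane-1-carboxylate | C(#C[C@@H]1CC[C@H]1C(=O)ON3C(=O)c4c(Cl)c(Cl)c(Cl)c(Cl)c4C3=O)c1ccc(-c2cccs2)s1 | intermediate
12 | cardopatine, (1R,2R)-1,2-bis[(2,2'-bithiophen-5-yl)ethynyl]cyclobutane | C(#C[C@@H]1CC[C@H]1C#Cc1ccc(-c2cccs2)s1)c1ccc(-c2cccs2)s1 | target

## Step count and risk

Total steps: 9. Longest linear sequence: 7 steps (steps 1, 2, 5, 6, 7, 8, 9 from bromide 1); the ring branch from anhydride 5 runs through 6 steps (steps 3, 4, 6, 7, 8, 9).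

**Step 6 (key step).** Three things are most likely to go wrong:
- Direct acyl substitution of the activated ester, or addition to the methyl ester, by the alkynylmagnesium may outrun electron transfer.
- Facial discrimination at the cyclobutyl radical may be incomplete.
- Base-induced loss of configuration at the ester α-carbon would lower the enantiopurity of everything that follows.

The fallback replaces the radical exchange by a polar homologation. It sets out from 6 and returns at 9.
- Acid 6 is converted with ethanethiol, EDC·HCl and DMAP into the thioester methyl (1R,2S)-2-[(ethylsulfanyl)carbonyl]cyclobutane-1-carboxylate F1.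
- Fukuyama reduction (Et3SiH, Pd/C, acetone) should give the cis aldehyde methyl (1R,2S)-2-formylcyclobutane-1-carboxylate F2.
- With K2CO3 in MeOH only the formyl-bearing carbon is labile, and it should equilibrate to the trans aldehyde methyl (1R,2R)-2-formylcyclobutane-1-carboxylate F3, which is not isolated.
- F3 is homologated in the same flask with dimethyl (1-diazo-2-oxopropyl)phosphonate to methyl (1R,2R)-2-ethynylcyclobutane-1-carboxylate F4.
- Sonogashira coupling of F4 with bromide 1 (PdCl2(PPh3)2, CuI, Et3N) gives 9.

**Step 9.** The arm at C2 is slim, so the facial bias on the second radical may be weaker than in step 6 and more of the cis diastereomer may form. Oxidative homocoupling of the alkynylmagnesium would consume the arm, and the stored solution of 8 may lose titre through adventitious protonation. The fallback keeps the configuration at C1 by never making it trigonal without a fixed neighbour, and it does not draw on 8. It sets out from 9 and returns at 12.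
- i-Bu2AlH (CH2Cl2, −78 to 0 °C) should give the alcohol {(1R,2R)-2-[(2,2'-bithiophen-5-yl)ethynyl]cyclobutyl}methanol F5.
- Dess–Martin periodinane gives the aldehyde (1R,2R)-2-[(2,2'-bithiophen-5-yl)ethynyl]cyclobutane-1-carbaldehyde F6. Its formyl-bearing carbon can only equilibrate against a fixed propargylic neighbour, which favours trans.
- Ohira–Bestmann homologation (K2CO3, MeOH) gives the terminal alkyne 5-{[(1R,2R)-2-ethynylcyclobutyl]ethynyl}-2,2'-bithiophene F7.
- Sonogashira coupling of F7 with bromide 1 gives 12.

**Step 3.** The small, flat cyclobutane anhydride offers the alkaloid less to distinguish than larger meso anhydrides, so enantiotopic group discrimination may be insufficient or of the opposite sense. The fallback replaces reagent control by resolution. It sets out from 5 and returns at 6.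
- Uncatalysed methanolysis (MeOH, reflux) gives racemic cis-2-(methoxycarbonyl)cyclobutane-1-carboxylic acid F8.
- Fractional crystallisation with one enantiomer of 1-phenylethylamine, of the sense that brings the (1S,2R)-acid out of solution, should give the salt 1-phenylethylammonium (1S,2R)-2-(methoxycarbonyl)cyclobutane-1-carboxylate F9. One trial run shows which salt is the less soluble and settles the choice.
- Acidification of F9 releases 6.

## Further compounds

F1 | step 6 | methyl (1R,2S)-2-[(ethylsulfanyl)carbonyl]cyclobutane-1-carboxylate | CCSC(=O)[C@H]1CC[C@H]1C(=O)OC
F2 | step 6 | methyl (1R,2S)-2-formylcyclobutane-1-carboxylate | O=C[C@H]1CC[C@H]1C(=O)OC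
F3 | step 6 | methyl (1R,2R)-2-formylcyclobutane-1-carboxylate | O=C[C@@H]1CC[C@H]1C(=O)OC
F4 | step 6 | methyl (1R,2R)-2-ethynylcyclobutane-1-carboxylate | C#C[C@@H]1CC[C@H]1C(=O)OC
F5 | step 9 | {(1R,2R)-2-[(2,2'-bithiophen-5-yl)ethynyl]cyclobutyl}methanol | C(#C[C@@H]1CC[C@H]1CO)c1ccc(-c2cccs2)s1
F6 | step 9 | (1R,2R)-2-[(2,2'-bithiophen-5-yl)ethynyl]cyclobutane-1-carbaldehyde | C(#C[C@@H]1CC[C@H]1C=O)c1ccc(-c2cccs2)s1
F7 | step 9 | 5-{[(1R,2R)-2-ethynylcyclobutyl]ethynyl}-2,2'-bithiophene | C(#C[C@@H]1CC[C@H]1C#C)c1ccc(-c2cccs2)s1
F8 | step 3 | racemic cis-2-(methoxycarbonyl)cyclobutane-1-carboxylic acid (both enantiomers) | OC(=O)[C@H]1CC[C@H]1C(=O)OC.OC(=O)[C@@H]1CC[C@@H]1C(=O)OC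
F9 | step 3 | 1-phenylethylammonium (1S,2R)-2-(methoxycarbonyl)cyclobutane-1-carboxylate (one enantiomer of the amine, whose configuration the SMILES omits) | [O-]C(=O)[C@H]1CC[C@H]1C(=O)OC.CC([NH3+])c1ccccc1
A1 | alternative 1 | (1R,2R)-cyclobutane-1,2-dicarboxylic acid | OC(=O)[C@@H]1CC[C@H]1C(=O)O
A2 | alternative 1 | (1R,2R)-cyclobutane-1,2-dicarbaldehyde | O=C[C@@H]1CC[C@H]1C=O
A3 | alternative 1 | (1R,2R)-1,2-diethynylcyclobutane | C#C[C@@H]1CC[C@H]1C#C
A4 | alternative 2 | 5-(but-3-en-1-yn-1-yl)-2,2'-bithiophene | C=CC#Cc1ccc(-c2cccs2)s1
A5 | alternative 3 | (2S,5S)-2,5-bis[(trimethylsilyl)ethynyl]pyrrolidine | C[Si](C)(C)C#C[C@@H]1CC[C@@H](C#C[Si](C)(C)C)N1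
A6 | alternative 3 | (3R,6R)-1,8-bis(trimethylsilyl)octa-1,7-diyne-3,6-diol | C[Si](C)(C)C#C[C@H](O)CC[C@@H](O)C#C[Si](C)(C)C
A7 | alternative 3 | 1,8-bis(trimethylsilyl)octa-1,7-diyne-3,6-dione | C[Si](C)(C)C#CC(=O)CCC(=O)C#C[Si](C)(C)C
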